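**Plan**

- Numbering used throughout: C1 is the carboxyl carbon, the 1,2-dioxolane is O–O–C3–C4–C5, C7 carries the chain methyl, and the E alkenes are C12=C13 and C16=C17 (phenyl on C17).
- Cuts, in retrosynthetic order: the ring O–C3 bond (leaving a C5 hydroperoxide beside an oxetane built from C3, C2, C1 and O); then the C5–OO bond (leaving an oxetane built from C5, C4, C3 and O, plus H2O2); then C12=C13 (sulfone plus aldehyde). C4, C3, C2 and C1 each trace back to a CH2 of trimethylsulfoxonium iodide.
- Enabling feature: ring carbons C3 and C5 are both quaternary, methyl-substituted C–O centres, and the oxygens on C5, C3 and C1 lie in a 1,3,5 pattern. Each ring carbon can therefore be the substituted carbon of a 2-methyl-2-alkyloxetane whose second O-bearing carbon (C3, later C1) has to carry oxygen in the target anyway.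
- Forward order: the chain is joined first (C12=C13). The C5 oxetane is then made and opened by H2O2, C3 is raised to a methyl ketone, and the C3 oxetane is made. The 1,2-dioxolane, the only ring of the target, is closed last, and C1 is oxidised to the acid.
- Stereochemistry: C7 comes from (R)-citronellal (1). C5 is set by catalyst-controlled methylene transfer and then inverted on perhydrolysis. C3 is set by the enantiomeric catalyst and then inverted in the ring closure. Both alkenes are E, from a Johnson–Claisen rearrangement and a Julia–Kocienski olefination.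

Key step: step 21

Assumption: LaLi3[(S)-binaphthoxide]3 is taken to give the (S)-oxirane from an alkyl methyl ketone (methyl versus CH2R discrimination); if a test on ketone 14 shows the opposite sense, the two catalyst enantiomers are exchanged between steps 13 and 19 and nothing else changes.

**Route**

Step 1
Reactants: 1 (R)-citronellal
Product: 2 (4R)-4,8-dimethylnon-7-en-2-ol (both C2 epimers)
Conditions: MeMgBr, THF, −78 → 0 °C; aq. NH4Cl
Reagents that add atoms: methylmagnesium bromide, C[Mg]Br
Why: Grignard addition to the aldehyde installs the future C5 methyl; the carbinol configuration is irrelevant because it is oxidised in step 12, and the C7 centre is not touched.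

Step 2
Reactants: 2 (4R)-4,8-dimethylnon-7-en-2-ol
Product: 3 tert-butyl{[(4R)-4,8-dimethylnon-7-en-2-yl]oxy}dimethylsilane
Conditions: TBSCl, imidazole, DMF, rt
Reagents that add atoms: tert-butyldimethylsilyl chloride, CC(C)(C)[Si](C)(C)Cl
Why: Standard silylation of a secondary alcohol, masking C5 through the chain-building steps.

Step 3
Reactants: 3 tert-butyl{[(4R)-4,8-dimethylnon-7-en-2-yl]oxy}dimethylsilane
Product: 4 methyl (2E,6R)-8-[(tert-butyldimethylsilyl)oxy]-6-methylnon-2-enoate
Conditions: methyl acrylate (5 equiv), second-generation Hoveyda–Grubbs catalyst (5 mol%), CH2Cl2, 40 °C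
Reagents that add atoms: methyl acrylate, C=CC(=O)OC
Why: Olefin cross-metathesis of a prenyl-type trisubstituted alkene with an acrylate is a well-behaved pairing that expels 2-methylpropene, gives the E enoate and adds C11 and C12 in one operation.

Step 4
Reactants: 4 methyl (2E,6R)-8-[(tert-butyldimethylsilyl)oxy]-6-methylnon-2-enoate
Product: 5 methyl (6R)-8-[(tert-butyldimethylsilyl)oxy]-6-methylnonanoate
Conditions: H2 (1 atm), 10% Pd/C, EtOAc, rt
Reagents that add atoms: none
Why: Heterogeneous hydrogenation of the conjugated alkene; ester and silyl ether are inert and no other alkene is present yet.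

Step 5
Reactants: 5 methyl (6R)-8-[(tert-butyldimethylsilyl)oxy]-6-methylnonanoate
Product: 6 (6R)-8-[(tert-butyldimethylsilyl)oxy]-6-methylnonanal
Conditions: iBu2AlH (1.05 equiv), CH2Cl2, −78 °C; aq. KNaC4H4O6
Reagents that add atoms: none
Why: Partial ester reduction stops at the tetrahedral aluminium hemiacetal at low temperature and releases the C12 aldehyde on work-up.

Step 6
Reactants: 7 1-phenylprop-2-en-1-ol (racemic)
Product: 8 ethyl (4E)-5-phenylpent-4-enoate
Conditions: CH3C(OEt)3 (5 equiv), EtCO2H (cat.), 140 °C, EtOH distilled off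
Reagents that add atoms: triethyl orthoacetate, CC(OCC)(OCC)OCC
Why: Johnson–Claisen rearrangement through a chair transition state with phenyl equatorial gives the E styrenyl alkene C16=C17 and adds C13 and C14; the racemic carbinol centre is destroyed.

Step 7
Reactants: 8 ethyl (4E)-5-phenylpent-4-enoate
Product: 9 (4E)-5-phenylpent-4-en-1-ol
Conditions: LiAlH4, Et2O, 0 °C
Reagents that add atoms: none
Why: Hydride reduction of the ester to the primary alcohol; the non-conjugated-to-carbonyl styrene is not reduced.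

Step 8
Reactants: 9 (4E)-5-phenylpent-4-en-1-ol
Product: 10 1-phenyl-5-{[(4E)-5-phenylpent-4-en-1-yl]sulfanyl}-1H-tetrazole
Conditions: 1-phenyl-1H-tetrazole-5-thiol, PPh3, DIAD, THF, 0 °C → rt
Reagents that add atoms: 1-phenyl-1H-tetrazole-5-thiol, Sc1nnnn1-c1ccccc1
Why: Mitsunobu thioetherification of a primary alcohol with an acidic heteroaryl thiol.

Step 9
Reactants: 10 1-phenyl-5-{[(4E)-5-phenylpent-4-en-1-yl]sulfanyl}-1H-tetrazole
Product: 11 1-phenyl-5-{[(4E)-5-phenylpent-4-en-1-yl]sulfonyl}-1H-tetrazole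
Conditions: 30% aq. H2O2, (NH4)6Mo7O24·4H2O (10 mol%), EtOH, 0 °C → rt
Reagents that add atoms: hydrogen peroxide, OO
Why: Molybdate-catalysed peroxide oxidation takes the sulfide to the sulfone and leaves an unactivated styrene alone, where a peracid would epoxidise it.

Step 10
Reactants: 6 (6R)-8-[(tert-butyldimethylsilyl)oxy]-6-methylnonanal and 11 1-phenyl-5-{[(4E)-5-phenylpent-4-en-1-yl]sulfonyl}-1H-tetrazole
Product: 12 tert-butyldimethyl{[(4R,9E,13E)-4-methyl-14-phenyltetradeca-9,13-dien-2-yl]oxy}silane
Conditions: 11, KN(SiMe3)2, DME, −60 °C; then 6, −60 °C → rt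
Reagents that add atoms: none
Why: Julia–Kocienski olefination of an unbranched aldehyde with a 1-phenyltetrazolyl sulfone under potassium/DME conditions forms C12=C13 with E selectivity through the anti adduct and Smiles rearrangement.

Step 11
Reactants: 12 tert-butyldimethyl{[(4R,9E,13E)-4-methyl-14-phenyltetradeca-9,13-dien-2-yl]oxy}silane
Product: 13 (4R,9E,13E)-4-methyl-14-phenyltetradeca-9,13-dien-2-ol (both C2 epimers)
Conditions: Bu4NF, THF, rt
Reagents that add atoms: none
Why: Fluoride cleavage of the silyl ether.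

Step 12
Reactants: 13 (4R,9E,13E)-4-methyl-14-phenyltetradeca-9,13-dien-2-ol
Product: 14 (4R,9E,13E)-4-methyl-14-phenyltetradeca-9,13-dien-2-one
Conditions: Dess–Martin periodinane, NaHCO3, CH2Cl2, rt
Reagents that add atoms: none
Why: Dess–Martin oxidation converges both carbinol epimers on the methyl ketone (carbonyl carbon is C5) without touching the alkenes or the β-stereocentre C7.

Step 13
Reactants: 14 (4R,9E,13E)-4-methyl-14-phenyltetradeca-9,13-dien-2-one and 15 trimethylsulfoxonium iodide
Product: 17 (2S)-2-methyl-2-[(2R,7E,11E)-2-methyl-12-phenyldodeca-7,11-dien-1-yl]oxetane, via oxirane 16 (not isolated)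
Conditions: 15, NaH, THF, reflux (ylide solution); 14, LaLi3[(S)-binaphthoxide]3 (5 mol%), (2,4,6-(MeO)3C6H2)3P=O (5 mol%), 5 Å MS, THF, rt; then more ylide and catalyst (15 mol%), 45 °C
Reagents that add atoms: trimethylsulfoxonium iodide (15), C[S+](C)(C)=O.[I-]
Why: Catalytic asymmetric Corey–Chaykovsky methylene transfer to a methyl ketone, followed in the same pot by sulfoxonium-ylide ring expansion of the 2,2-disubstituted epoxide (ylide opens the epoxide CH2, the γ-alkoxide expels DMSO in a 4-exo-tet closure), is a documented one-pot route to 2-methyl-2-alkyloxetanes; the catalyst distinguishes methyl from CH2R and so sets C5, the ring expansion does not touch C5, and the second stage should further enrich the major isomer.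

Step 14
Reactants: 17 (2S)-2-methyl-2-[(2R,7E,11E)-2-methyl-12-phenyldodeca-7,11-dien-1-yl]oxetane
Product: 18 (3R,5R,10E,14E)-3-hydroperoxy-3,5-dimethyl-15-phenylpentadeca-10,14-dien-1-ol
Conditions: anhydrous H2O2 in Et2O (10 equiv), Me3SiOTf (0.2 equiv), Et2O, −78 → −20 °C
Reagents that add atoms: hydrogen peroxide, OO
Why: Lewis-acid perhydrolysis of a 2,2-disubstituted oxetane is known to occur at the tertiary carbon with inversion on enantioenriched 2-methyl-2-alkyloxetanes, so the (S)-oxetane carbon should become the (R)-configured C5–OOH centre while the ring oxygen ends as the C3 primary alcohol; the isolated alkenes do not react with H2O2 without an oxidation catalyst.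

Step 15
Reactants: 18 (3R,5R,10E,14E)-3-hydroperoxy-3,5-dimethyl-15-phenylpentadeca-10,14-dien-1-ol
Product: 19 (3R,5R,10E,14E)-3-[(2-methoxypropan-2-yl)peroxy]-3,5-dimethyl-15-phenylpentadeca-10,14-dien-1-ol
Conditions: 2-methoxypropene (1.2 equiv), PPTS (5 mol%), CH2Cl2, −20 → 0 °C
Reagents that add atoms: 2-methoxypropene, C=C(C)OC
Why: Acid-catalysed monoperoxyketal formation; the more acidic, alpha-effect hydroperoxide should capture the 2-methoxyprop-2-yl cation ahead of the primary alcohol when the enol ether is limiting and the temperature is low, which also holds back ketal exchange onto the alcohol.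

Step 16
Reactants: 19 (3R,5R,10E,14E)-3-[(2-methoxypropan-2-yl)peroxy]-3,5-dimethyl-15-phenylpentadeca-10,14-dien-1-ol
Product: 20 (3R,5R,10E,14E)-3-[(2-methoxypropan-2-yl)peroxy]-3,5-dimethyl-15-phenylpentadeca-10,14-dienal
Conditions: Dess–Martin periodinane, NaHCO3, CH2Cl2, 0 °C; used at once
Reagents that add atoms: none
Why: Buffered Dess–Martin oxidation gives the β-peroxy aldehyde under non-basic conditions that should not trigger loss of the peroxide, and the peroxyketal is stable to the reagent.

Step 17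
Reactants: 20 (3R,5R,10E,14E)-3-[(2-methoxypropan-2-yl)peroxy]-3,5-dimethyl-15-phenylpentadeca-10,14-dienal
Product: 21 (4R,6R,11E,15E)-4-[(2-methoxypropan-2-yl)peroxy]-4,6-dimethyl-16-phenylhexadeca-11,15-dien-2-ol (both C2 epimers)
Conditions: MeTi(OiPr)3 (1.5 equiv), THF, −40 → 0 °C; aq. NH4Cl
Reagents that add atoms: methyltitanium triisopropoxide, C[Ti](OC(C)C)(OC(C)C)OC(C)C
Why: Carbonyl methylation by a non-basic, aldehyde-selective organotitanium reagent adds the C3 methyl without enolising the β-peroxy aldehyde or attacking the O–O bond; the new carbinol centre is removed in step 18.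

Step 18
Reactants: 21 (4R,6R,11E,15E)-4-[(2-methoxypropan-2-yl)peroxy]-4,6-dimethyl-16-phenylhexadeca-11,15-dien-2-ol
Product: 22 (4R,6R,11E,15E)-4-[(2-methoxypropan-2-yl)peroxy]-4,6-dimethyl-16-phenylhexadeca-11,15-dien-2-one
Conditions: Dess–Martin periodinane, NaHCO3, CH2Cl2, 0 °C → rt
Reagents that add atoms: none
Why: Dess–Martin oxidation of the secondary alcohol gives the methyl ketone whose carbonyl carbon is C3.

Step 19
Reactants: 22 (4R,6R,11E,15E)-4-[(2-methoxypropan-2-yl)peroxy]-4,6-dimethyl-16-phenylhexadeca-11,15-dien-2-one and 15 trimethylsulfoxonium iodide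
Product: 24 (2S)-2-[(2R,4R,9E,13E)-2-[(2-methoxypropan-2-yl)peroxy]-2,4-dimethyl-14-phenyltetradeca-9,13-dien-1-yl]-2-methyloxetane, via oxirane 23 (not isolated)
Conditions: ylide from 15/NaH in THF; 22 added slowly, LaLi3[(R)-binaphthoxide]3 (5 mol%), (2,4,6-(MeO)3C6H2)3P=O (5 mol%), 5 Å MS, THF, 0 °C → rt; then more ylide and catalyst (15 mol%), 45 °C
Reagents that add atoms: trimethylsulfoxonium iodide (15), C[S+](C)(C)=O.[I-]
Why: The same asymmetric Corey–Chaykovsky methylene transfer and ylide ring expansion as in step 13, run with the enantiomeric catalyst, should place the new CH2 on the opposite face relative to methyl and CH2R and so set C3 by catalyst control (R-oxirane, then S-oxetane by CIP priority change only); slow ketone addition to the Lewis-acid-bound, weakly basic ylide is meant to let 1,2-addition outrun enolisation toward C4.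

Step 20
Reactants: 24 (2S)-2-[(2R,4R,9E,13E)-2-[(2-methoxypropan-2-yl)peroxy]-2,4-dimethyl-14-phenyltetradeca-9,13-dien-1-yl]-2-methyloxetane
Product: 25 (2S)-2-[(2R,4R,9E,13E)-2-hydroperoxy-2,4-dimethyl-14-phenyltetradeca-9,13-dien-1-yl]-2-methyloxetane
Conditions: AcOH/THF/H2O (4:2:1), 0 °C → rt
Reagents that add atoms: none
Why: Hydrolysis of the 2-methoxyprop-2-yl monoperoxyketal proceeds in dilute acetic acid, well below the acidity needed to activate the oxetane, and touches no stereocentre.

Step 21
Reactants: 25 (2S)-2-[(2R,4R,9E,13E)-2-hydroperoxy-2,4-dimethyl-14-phenyltetradeca-9,13-dien-1-yl]-2-methyloxetane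
Product: 26 2-[(3R,5R)-3,5-dimethyl-5-[(2R,7E,11E)-2-methyl-12-phenyldodeca-7,11-dien-1-yl]-1,2-dioxolan-3-yl]ethan-1-ol
Conditions: Me3SiOTf (0.1 equiv), CH2Cl2, −78 → −40 °C; aq. NaHCO3
Reagents that add atoms: none
Why: Proposed new method: the silyl triflate binds the oxetane oxygen, lengthening the strained C3–O bond and placing positive charge on tertiary C3, and the terminal oxygen of the C5 hydroperoxide, held five atoms away, displaces the oxetane oxygen from the rear before a free cation forms; proton loss then returns the catalyst and leaves the former ring oxygen as the C1 alcohol. The closest known reaction types are the intermolecular Lewis-acid perhydrolysis of enantioenriched 2,2-disubstituted oxetanes with inversion (step 14) and exo-tet openings of epoxides by tethered hydroperoxides; not yet shown is closure by a tertiary hydroperoxide onto a fully substituted oxetane carbon to give a 3,3,5,5-tetrasubstituted 1,2-dioxolane with transfer of configuration. The 1,2-dioxolane (O1, O2, C3, C4, C5) closes in a 5-exo-tet mode while the oxetane opens to the C2–C1 hydroxyethyl arm. C3 is controlled by the oxetane configuration from step 19 through stereospecific inversion, which puts the C2 arm trans to the C5 side chain, and C5 is unchanged because its C–O bond is not involved. The step needs attack at C3 and not at the oxetane CH2 (a 7-endo closure at a carbon carrying no stabilised charge), and substitution rather than ionisation or elimination; the short tether, the tertiary character of C3, the alpha-effect nucleophile, the non-nucleophilic counter-ion and the low temperature are what should secure this.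

Step 22
Reactants: 26 2-[(3R,5R)-3,5-dimethyl-5-[(2R,7E,11E)-2-methyl-12-phenyldodeca-7,11-dien-1-yl]-1,2-dioxolan-3-yl]ethan-1-ol
Product: 28 2-[(3S,5R)-3,5-dimethyl-5-[(2R,7E,11E)-2-methyl-12-phenyldodeca-7,11-dien-1-yl]-1,2-dioxolan-3-yl]acetic acid, via aldehyde 27 (not isolated)
Conditions: TEMPO (0.2 equiv), PhI(OAc)2 (2.5 equiv), MeCN/H2O (1:1), 0 °C → rt
Reagents that add atoms: water, O
Why: Nitroxyl-catalysed oxidation with a hypervalent iodine co-oxidant in aqueous acetonitrile takes a primary alcohol through the aldehyde hydrate to the acid under mildly acidic conditions that leave the dialkyl peroxide, both alkenes and all three stereocentres alone (the C3 descriptor changes from R to S by CIP priority only).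

**Compound list**

1 | (R)-citronellal | C[C@H](CCC=C(C)C)CC=O | starting material
2 | (4R)-4,8-dimethylnon-7-en-2-ol (C2 epimers) | C[C@H](CCC=C(C)C)CC(C)O | intermediate
3 | tert-butyl{[(4R)-4,8-dimethylnon-7-en-2-yl]oxy}dimethylsilane | C[C@H](CCC=C(C)C)CC(C)O[Si](C)(C)C(C)(C)C | intermediate
4 | methyl (2E,6R)-8-[(tert-butyldimethylsilyl)oxy]-6-methylnon-2-enoate | C[C@H](CC/C=C/C(=O)OC)CC(C)O[Si](C)(C)C(C)(C)C | intermediate
5 | methyl (6R)-8-[(tert-butyldimethylsilyl)oxy]-6-methylnonanoate | C[C@H](CCCCC(=O)OC)CC(C)O[Si](C)(C)C(C)(C)C | intermediate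
6 | (6R)-8-[(tert-butyldimethylsilyl)oxy]-6-methylnonanal | C[C@H](CCCCC=O)CC(C)O[Si](C)(C)C(C)(C)C | intermediate
7 | 1-phenylprop-2-en-1-ol (racemic) | C=CC(O)c1ccccc1 | starting material
8 | ethyl (4E)-5-phenylpent-4-enoate | CCOC(=O)CC/C=C/c1ccccc1 | intermediate
9 | (4E)-5-phenylpent-4-en-1-ol | OCCC/C=C/c1ccccc1 | intermediate
10 | 1-phenyl-5-{[(4E)-5-phenylpent-4-en-1-yl]sulfanyl}-1H-tetrazole | C(CC/C=C/c1ccccc1)Sc1nnnn1-c1ccccc1 | intermediate
11 | 1-phenyl-5-{[(4E)-5-phenylpent-4-en-1-yl]sulfonyl}-1H-tetrazole | O=S(=O)(CCC/C=C/c1ccccc1)c1nnnn1-c1ccccc1 | intermediate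
12 | tert-butyldimethyl{[(4R,9E,13E)-4-methyl-14-phenyltetradeca-9,13-dien-2-yl]oxy}silane | C[C@H](CCCC/C=C/CC/C=C/c1ccccc1)CC(C)O[Si](C)(C)C(C)(C)C | intermediate
13 | (4R,9E,13E)-4-methyl-14-phenyltetradeca-9,13-dien-2-ol (C2 epimers) | C[C@H](CCCC/C=C/CC/C=C/c1ccccc1)CC(C)O | intermediate
14 | (4R,9E,13E)-4-methyl-14-phenyltetradeca-9,13-dien-2-one | C[C@H](CCCC/C=C/CC/C=C/c1ccccc1)CC(C)=O | intermediate
15 | trimethylsulfoxonium iodide | C[S+](C)(C)=O.[I-] | starting material
16 | (2S)-2-methyl-2-[(2R,7E,11E)-2-methyl-12-phenyldodeca-7,11-dien-1-yl]oxirane | C[C@H](CCCC/C=C/CC/C=C/c1ccccc1)C[C@@]1(C)CO1 | intermediate (not isolated)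
17 | (2S)-2-methyl-2-[(2R,7E,11E)-2-methyl-12-phenyldodeca-7,11-dien-1-yl]oxetane | C[C@H](CCCC/C=C/CC/C=C/c1ccccc1)C[C@@]1(C)CCO1 | intermediate
18 | (3R,5R,10E,14E)-3-hydroperoxy-3,5-dimethyl-15-phenylpentadeca-10,14-dien-1-ol | C[C@H](CCCC/C=C/CC/C=C/c1ccccc1)C[C@@](C)(OO)CCO | intermediate
19 | (3R,5R,10E,14E)-3-[(2-methoxypropan-2-yl)peroxy]-3,5-dimethyl-15-phenylpentadeca-10,14-dien-1-ol | C[C@H](CCCC/C=C/CC/C=C/c1ccccc1)C[C@@](C)(OOC(C)(C)OC)CCO | intermediate
20 | (3R,5R,10E,14E)-3-[(2-methoxypropan-2-yl)peroxy]-3,5-dimethyl-15-phenylpentadeca-10,14-dienal | C[C@H](CCCC/C=C/CC/C=C/c1ccccc1)C[C@@](C)(OOC(C)(C)OC)CC=O | intermediate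
21 | (4R,6R,11E,15E)-4-[(2-methoxypropan-2-yl)peroxy]-4,6-dimethyl-16-phenylhexadeca-11,15-dien-2-ol (C2 epimers) | C[C@H](CCCC/C=C/CC/C=C/c1ccccc1)C[C@@](C)(OOC(C)(C)OC)CC(C)O | intermediate
22 | (4R,6R,11E,15E)-4-[(2-methoxypropan-2-yl)peroxy]-4,6-dimethyl-16-phenylhexadeca-11,15-dien-2-one | C[C@H](CCCC/C=C/CC/C=C/c1ccccc1)C[C@@](C)(OOC(C)(C)OC)CC(C)=O | intermediate
23 | (2R)-2-[(2R,4R,9E,13E)-2-[(2-methoxypropan-2-yl)peroxy]-2,4-dimethyl-14-phenyltetradeca-9,13-dien-1-yl]-2-methyloxirane | C[C@H](CCCC/C=C/CC/C=C/c1ccccc1)C[C@@](C)(OOC(C)(C)OC)C[C@]1(C)CO1 | intermediate (not isolated)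
24 | (2S)-2-[(2R,4R,9E,13E)-2-[(2-methoxypropan-2-yl)peroxy]-2,4-dimethyl-14-phenyltetradeca-9,13-dien-1-yl]-2-methyloxetane | C[C@H](CCCC/C=C/CC/C=C/c1ccccc1)C[C@@](C)(OOC(C)(C)OC)C[C@]1(C)CCO1 | intermediate
25 | (2S)-2-[(2R,4R,9E,13E)-2-hydroperoxy-2,4-dimethyl-14-phenyltetradeca-9,13-dien-1-yl]-2-methyloxetane | C[C@H](CCCC/C=C/CC/C=C/c1ccccc1)C[C@@](C)(OO)C[C@]1(C)CCO1 | intermediate
26 | 2-[(3R,5R)-3,5-dimethyl-5-[(2R,7E,11E)-2-methyl-12-phenyldodeca-7,11-dien-1-yl]-1,2-dioxolan-3-yl]ethan-1-ol | C[C@H](CCCC/C=C/CC/C=C/c1ccccc1)C[C@]1(C)C[C@@](C)(CCO)OO1 | intermediate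
27 | 2-[(3S,5R)-3,5-dimethyl-5-[(2R,7E,11E)-2-methyl-12-phenyldodeca-7,11-dien-1-yl]-1,2-dioxolan-3-yl]acetaldehyde | C[C@H](CCCC/C=C/CC/C=C/c1ccccc1)C[C@]1(C)C[C@@](C)(CC=O)OO1 | intermediate (not isolated)
28 | 2-[(3S,5R)-3,5-dimethyl-5-[(2R,7E,11E)-2-methyl-12-phenyldodeca-7,11-dien-1-yl]-1,2-dioxolan-3-yl]acetic acid (CNP0204107.3) | C[C@H](CCCC/C=C/CC/C=C/c1ccccc1)C[C@]1(C)C[C@@](C)(CC(=O)O)OO1 | target

**Count**

Total steps: 22. Longest linear sequence: 18 steps (steps 1–5 and 10–22, from 1); the sulfone branch (steps 6–9) joins at step 10.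

**Steps most likely to fail**

1. Step 21 (proposed new method). The activated oxetane may ionise at C3 to a tertiary cation, which would scramble C3 or lead to elimination, and the tertiary hydroperoxide may rearrange under the Lewis acid. The fallback uses known peroxycarbenium chemistry, sets out from ketone 22 and returns at acid 28.
   - TsOH in methanol removes the peroxyketal of 22 and converts the resulting β-hydroperoxy ketone, through its cyclic hemiperketal, into the 3-methoxy-1,2-dioxolane F1.
   - TiCl4 in CH2Cl2 at −78 °C ionises F1 to the dioxolan-3-ylium ion, which is trapped by 1-(ethylsulfanyl)-1-(trimethylsilyloxy)ethene to give the S-ethyl dioxolane-3-thioacetate F2. The nucleophile is expected to enter anti to the larger C5 substituent; the C3 epimers would be separated by chromatography.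
   - Hydrolysis of the thioester with LiOH/H2O2 in aqueous THF gives 28.
   - This forms the C3–C2 bond on a preformed ring instead of the O–C3 bond.

2. Step 19. Enolisation of 22 toward C4 may expel the β-peroxide before the ylide adds, and the neighbouring quaternary peroxide may erode catalyst control. The fallback builds the oxetane by aldol addition and Williamson closure, sets out from ketone 22 and returns at oxetane 24.
   - The cerium enolate of ethyl acetate (LiN(iPr)2, EtOAc, CeCl3, THF, −78 °C) adds to 22 to give the β-hydroxy ester F3.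
   - LiBH4 reduces the ester to the 1,3-diol F4.
   - TsCl/pyridine gives the primary monotosylate F5, and KOtBu in THF closes the oxetane 24.
   - C3 is then not catalyst-controlled; the C3 epimers would be separated at F4 or 24.

3. Step 17. Base-induced β-elimination of the peroxyketal from aldehyde 20, or attack of the methyl-metal on the O–O bond, may compete with carbonyl addition. The fallback avoids isolating or methylating the aldehyde, sets out from alcohol 19 and returns at ketone 22.
   - TEMPO/PhI(OAc)2 in aqueous MeCN oxidises 19 directly to the β-peroxy carboxylic acid F6.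
   - Coupling with N,O-dimethylhydroxylamine (EDC) gives the Weinreb amide F7.
   - MeMgBr in THF at −40 °C gives 22 through the stable chelated tetrahedral intermediate.

**Further compounds**

F1 | step 21 | (5R)-3-methoxy-3,5-dimethyl-5-[(2R,7E,11E)-2-methyl-12-phenyldodeca-7,11-dien-1-yl]-1,2-dioxolane (both C3 epimers) | C[C@H](CCCC/C=C/CC/C=C/c1ccccc1)C[C@]1(C)CC(C)(OC)OO1
F2 | step 21 | S-ethyl 2-[(3S,5R)-3,5-dimethyl-5-[(2R,7E,11E)-2-methyl-12-phenyldodeca-7,11-dien-1-yl]-1,2-dioxolan-3-yl]ethanethioate | C[C@H](CCCC/C=C/CC/C=C/c1ccccc1)C[C@]1(C)C[C@@](C)(CC(=O)SCC)OO1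
F3 | step 19 | ethyl (3R,5R,7R,12E,16E)-3-hydroxy-5-[(2-methoxypropan-2-yl)peroxy]-3,5,7-trimethyl-17-phenylheptadeca-12,16-dienoate | C[C@H](CCCC/C=C/CC/C=C/c1ccccc1)C[C@@](C)(OOC(C)(C)OC)C[C@](O)(C)CC(=O)OCC
F4 | step 19 | (3S,5R,7R,12E,16E)-5-[(2-methoxypropan-2-yl)peroxy]-3,5,7-trimethyl-17-phenylheptadeca-12,16-diene-1,3-diol | C[C@H](CCCC/C=C/CC/C=C/c1ccccc1)C[C@@](C)(OOC(C)(C)OC)C[C@](O)(C)CCO
F5 | step 19 | (3S,5R,7R,12E,16E)-3-hydroxy-5-[(2-methoxypropan-2-yl)peroxy]-3,5,7-trimethyl-17-phenylheptadeca-12,16-dien-1-yl 4-methylbenzenesulfonate | C[C@H](CCCC/C=C/CC/C=C/c1ccccc1)C[C@@](C)(OOC(C)(C)OC)C[C@](O)(C)CCOS(=O)(=O)c1ccc(C)cc1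
F6 | step 17 | (3R,5R,10E,14E)-3-[(2-methoxypropan-2-yl)peroxy]-3,5-dimethyl-15-phenylpentadeca-10,14-dienoic acid | C[C@H](CCCC/C=C/CC/C=C/c1ccccc1)C[C@@](C)(OOC(C)(C)OC)CC(=O)O
F7 | step 17 | (3R,5R,10E,14E)-N-methoxy-3-[(2-methoxypropan-2-yl)peroxy]-N,3,5-trimethyl-15-phenylpentadeca-10,14-dienamide | C[C@H](CCCC/C=C/CC/C=C/c1ccccc1)C[C@@](C)(OOC(C)(C)OC)CC(=O)N(C)OC
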